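**Retrosynthetic overview**
1. Target 34 ⇐ hydrogenolysis of tri-benzyl ether 33. The C2''–aryl bond of unit 2 (the 4'-methoxy flavanone) comes from an asymmetric conjugate arylation of chromone 27, so ring C of unit 2 is formed last.
2. Chromone 27 ⇐ acetylation and one-carbon annulation on the 2,6-dihydroxy-4-benzyloxyphenyl ring of flavanone 21. The benzyl ether blocks O-5'', so closure can only use the oxygen next to the interflavanone bond.
3. Ring C of unit 1 (the 4'-hydroxy flavanone) ⇐ enantioselective dehydrative C2–O closure of aldol 19.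
4. The C3–C8'' interflavanone bond ⇐ 1,2-aryl shift of a β-oxido carbenoid made from symmetric benzophenone 10 and CH2Br2; the resulting enolate is trapped by aldehyde 13.
5. Benzophenone 10 ⇐ two molecules of a phloroglucinol triether (from resorcinol by C–H borylation/oxidation) and a C1 unit.

Assumption: the absolute sense of induction of the chiral catalyst of step 15 is assigned by analogy with its closest precedents; if it is found opposite, the mirror-image catalyst is used. In step 9 whichever catalyst enantiomer delivers the drawn product is taken.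

**Route**

Step 1
Reactants: 1 resorcinol
Product: 2 1,3-bis(methoxymethoxy)benzene
Conditions: NaH, MOMCl, DMF, 0 °C → rt
Reagents that add atoms: chloromethyl methyl ether, COCCl
Why: Williamson-type O-alkylation of both phenoxides installs the acetal groups that later direct ortho-lithiation.

Step 2
Reactants: 2 1,3-bis(methoxymethoxy)benzene
Product: 4 3,5-bis(methoxymethoxy)phenol, via arylboronate 3 (not isolated)
Conditions: [Ir(OMe)(cod)]2 (1.5 mol %), 4,4'-di-tert-butyl-2,2'-bipyridine (3 mol %), B2pin2 (1.0 equiv), THF, 80 °C; then 30% H2O2, aq. NaOH, 0 °C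
Reagents that add atoms: hydrogen peroxide, OO
Why: Sterically controlled iridium-catalysed C–H borylation occurs only at the position meta to both substituents, and boronate oxidation then gives the phloroglucinol pattern (borylation/oxidation sequence).

Step 3
Reactants: 4 3,5-bis(methoxymethoxy)phenol
Product: 5 1-(benzyloxy)-3,5-bis(methoxymethoxy)benzene
Conditions: BnBr, K2CO3, DMF, rt
Reagents that add atoms: benzyl bromide, BrCc1ccccc1
Why: Williamson etherification marks the oxygen that becomes O-7 of unit 1 and O-5'' of unit 2 with a group that does not direct lithiation and is removed only at the end.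

Step 4
Reactants: 5 1-(benzyloxy)-3,5-bis(methoxymethoxy)benzene (2 equiv); 6 N,N-dimethylcarbamoyl chloride
Product: 10 bis[4-(benzyloxy)-2,6-bis(methoxymethoxy)phenyl]methanone, via aryllithium 7 (not isolated), via benzamide 8 (not isolated), via tetrahedral lithium alkoxide 9 (not isolated)
Conditions: n-BuLi (1.05 equiv), THF, 0 °C; then 6 (0.5 equiv), −78 °C → rt; H2O
Reagents that add atoms: none
Why: Directed ortho-metalation between the two acetal groups, then double acylation of the carbamoyl chloride, gives the ketone because the tetrahedral adduct 9 resists a third addition (diaryl ketone synthesis from an aryllithium and a carbamoyl chloride).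

Step 5
Reactants: 11 4-methylphenol
Product: 12 4-hydroxybenzaldehyde
Conditions: O2 (1 atm), CoCl2·6H2O (1 mol %), NaOH (3 equiv), MeOH, 60 °C; then aq. HCl
Reagents that add atoms: dioxygen, O=O
Why: Cobalt-catalysed aerobic oxidation of the para-cresolate methyl group proceeds through the quinone methide and stops at the aldehyde (benzylic autoxidation).

Step 6
Reactants: 12 4-hydroxybenzaldehyde
Product: 13 4-(benzyloxy)benzaldehyde
Conditions: BnBr, K2CO3, DMF, rt
Reagents that add atoms: benzyl bromide, BrCc1ccccc1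
Why: Williamson etherification protects the phenol that would otherwise quench the enolate in step 7.

Step 7
Reactants: 10 bis[4-(benzyloxy)-2,6-bis(methoxymethoxy)phenyl]methanone; 14 dibromomethane; 13 4-(benzyloxy)benzaldehyde
Product: 18 1,2-bis[4-(benzyloxy)-2,6-bis(methoxymethoxy)phenyl]-3-[4-(benzyloxy)phenyl]-3-hydroxypropan-1-one (racemic diastereomer mixture), via dibromomethyl carbinolate 15 (not isolated), via β-oxido carbenoid 16 (not isolated), via lithium enolate 17 (not isolated)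
Conditions: 14, lithium 2,2,6,6-tetramethylpiperidide, THF, −78 °C; n-BuLi (1.05 equiv), −78 → −20 °C; then 13, −78 °C; AcOH
Reagents that add atoms: none
Why: Dibromomethyllithium adds to the non-enolisable ketone, Br/Li exchange gives a β-oxido carbenoid, and its electron-rich aryl group makes an anionotropic 1,2-shift with loss of LiBr (carbenoid ketone homologation) to forge the C3–C8'' bond as a deoxybenzoin enolate, which adds to 13 in an aldol reaction; the two new stereocentres form unselectively and are reset in step 9.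

Step 8
Reactants: 18 1,2-bis[4-(benzyloxy)-2,6-bis(methoxymethoxy)phenyl]-3-[4-(benzyloxy)phenyl]-3-hydroxypropan-1-one
Product: 19 1-[4-(benzyloxy)-2-hydroxy-6-(methoxymethoxy)phenyl]-2-[4-(benzyloxy)-2,6-bis(methoxymethoxy)phenyl]-3-[4-(benzyloxy)phenyl]-3-hydroxypropan-1-one
Conditions: MgBr2·OEt2 (2 equiv), Et2O/CH2Cl2, 0 °C; aq. NaHCO3
Reagents that add atoms: none
Why: Chelation of magnesium between the ketone and an ortho acetal oxygen activates only an acetal on the acyl-bearing ring (chelation-controlled acetal cleavage), and the hydrogen bond of the freed phenol to the carbonyl prevents a second cleavage.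

Step 9
Reactants: 19 1-[4-(benzyloxy)-2-hydroxy-6-(methoxymethoxy)phenyl]-2-[4-(benzyloxy)-2,6-bis(methoxymethoxy)phenyl]-3-[4-(benzyloxy)phenyl]-3-hydroxypropan-1-one
Product: 20 (2R,3S)-7-(benzyloxy)-2-[4-(benzyloxy)phenyl]-3-[4-(benzyloxy)-2,6-bis(methoxymethoxy)phenyl]-5-(methoxymethoxy)-2,3-dihydro-4H-chromen-4-one
Conditions: 3,3'-bis(2,4,6-triisopropylphenyl)-1,1'-binaphthyl-2,2'-diyl N-triflylphosphoramide (10 mol %; enantiomer chosen for the (2R) product), toluene (0.02 M), −40 → 0 °C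
Reagents that add atoms: none
Why: Proposed new method: the strong chiral acid ionises the 4-benzyloxybenzylic alcohol to a contact ion pair whose phosphoramide anion is hydrogen-bonded to the ketone-chelated phenol, so six-membered C–O closure (or, after loss of the α-proton, acid-catalysed oxa-Michael closure of the same ion-paired cation) sets C2 as R under catalyst control from either diastereomer of 19 (enantioconvergent dehydrative etherification), and C3 then equilibrates through the enol to the diequatorial 2,3-trans (3S) isomer; the closest known reaction types are chiral N-triflylphosphoramide-catalysed allylic etherification of phenols to 2H-chromenes through chiral contact ion pairs and chiral phosphoric acid-catalysed additions to para-quinone methides formed in situ.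

Step 10
Reactants: 20 (2R,3S)-7-(benzyloxy)-2-[4-(benzyloxy)phenyl]-3-[4-(benzyloxy)-2,6-bis(methoxymethoxy)phenyl]-5-(methoxymethoxy)-2,3-dihydro-4H-chromen-4-one
Product: 21 (2R,3S)-7-(benzyloxy)-2-[4-(benzyloxy)phenyl]-3-[4-(benzyloxy)-2,6-dihydroxyphenyl]-5-hydroxy-2,3-dihydro-4H-chromen-4-one
Conditions: HCl (1.25 M in MeOH), rt → 35 °C
Reagents that add atoms: none
Why: Acid-catalysed acetal exchange with methanol removes the three remaining acetal groups while the benzyl ethers stay and the trans stereocentres (already the thermodynamic arrangement at C3) are untouched.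

Step 11
Reactants: 21 (2R,3S)-7-(benzyloxy)-2-[4-(benzyloxy)phenyl]-3-[4-(benzyloxy)-2,6-dihydroxyphenyl]-5-hydroxy-2,3-dihydro-4H-chromen-4-one; 22 acetonitrile
Product: 24 (2R,3S)-3-[3-acetyl-4-(benzyloxy)-2,6-dihydroxyphenyl]-7-(benzyloxy)-2-[4-(benzyloxy)phenyl]-5-hydroxy-2,3-dihydro-4H-chromen-4-one, via ketiminium chloride 23 (not isolated)
Conditions: HCl (g), ZnCl2, Et2O, 0 °C; then H2O, 60 °C
Reagents that add atoms: water, O
Why: Houben–Hoesch acylation attacks only the free resorcinol-type ring, whose two open positions are equivalent and each lie between a free hydroxyl and the benzyl ether; the acyl-deactivated ring A of unit 1 does not react.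

Step 12
Reactants: 24 (2R,3S)-3-[3-acetyl-4-(benzyloxy)-2,6-dihydroxyphenyl]-7-(benzyloxy)-2-[4-(benzyloxy)phenyl]-5-hydroxy-2,3-dihydro-4H-chromen-4-one; 25 N,N-dimethylformamide dimethyl acetal
Product: 27 5-(benzyloxy)-8-{(2R,3S)-7-(benzyloxy)-2-[4-(benzyloxy)phenyl]-5-hydroxy-4-oxo-3,4-dihydro-2H-chromen-3-yl}-7-hydroxy-4H-chromen-4-one, via enaminone 26 (not isolated)
Conditions: 25 (1.5 equiv), toluene, 60 °C; then aq. HCl, CH2Cl2, rt
Reagents that add atoms: none
Why: Condensation at the acetyl group gives an enaminone, and acid then closes the pyranone by addition–elimination through the only free ortho hydroxyl (enaminone chromone synthesis), which fixes the 3,8''-linkage because O-5'' is benzylated; the aprotic medium disfavours base-induced opening of unit 1.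

Step 13
Reactants: 28 4-bromophenol
Product: 29 1-bromo-4-methoxybenzene
Conditions: MeI, K2CO3, acetone, reflux
Reagents that add atoms: iodomethane, CI
Why: Williamson O-methylation installs the only methyl ether of the target.

Step 14
Reactants: 29 1-bromo-4-methoxybenzene
Product: 32 (4-methoxyphenyl)boronic acid, via Grignard reagent 30 (not isolated), via dimethyl boronate 31 (not isolated)
Conditions: Mg, THF, rt; B(OMe)3, −78 °C → rt; aq. HCl
Reagents that add atoms: trimethyl borate, COB(OC)OC; water, O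
Why: Grignard formation, borylation with the borate ester and hydrolysis is the standard arylboronic acid synthesis.

Step 15
Reactants: 27 5-(benzyloxy)-8-{(2R,3S)-7-(benzyloxy)-2-[4-(benzyloxy)phenyl]-5-hydroxy-4-oxo-3,4-dihydro-2H-chromen-3-yl}-7-hydroxy-4H-chromen-4-one; 32 (4-methoxyphenyl)boronic acid
Product: 33 (2S)-5-(benzyloxy)-8-{(2R,3S)-7-(benzyloxy)-2-[4-(benzyloxy)phenyl]-5-hydroxy-4-oxo-3,4-dihydro-2H-chromen-3-yl}-7-hydroxy-2-(4-methoxyphenyl)-2,3-dihydro-4H-chromen-4-one
Conditions: Pd(OCOCF3)2 (5 mol %), (R)-4-tert-butyl-2-(pyridin-2-yl)-4,5-dihydrooxazole (6 mol %), NH4PF6 (30 mol %), H2O (5 equiv), ClCH2CH2Cl, 50 °C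
Reagents that add atoms: none
Why: Palladium/pyridine-oxazoline-catalysed asymmetric conjugate addition of the arylboronic acid to the chromone sets C2'' as S under ligand control, and protonation of the palladium enolate gives the flavanone without base that could open unit 1.

Step 16
Reactants: 33 (2S)-5-(benzyloxy)-8-{(2R,3S)-7-(benzyloxy)-2-[4-(benzyloxy)phenyl]-5-hydroxy-4-oxo-3,4-dihydro-2H-chromen-3-yl}-7-hydroxy-2-(4-methoxyphenyl)-2,3-dihydro-4H-chromen-4-one
Product: 34 (2S)-8-[(2R,3S)-5,7-dihydroxy-2-(4-hydroxyphenyl)-4-oxo-3,4-dihydro-2H-chromen-3-yl]-5,7-dihydroxy-2-(4-methoxyphenyl)-2,3-dihydro-4H-chromen-4-one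
Conditions: H2 (1 atm), 10% Pd/C, EtOAc/MeOH, rt
Reagents that add atoms: none
Why: Neutral hydrogenolysis cleaves the three benzyl ethers and leaves the aryl ketones, the methyl ether and all three stereocentres intact.

**Compound list**

1 | resorcinol | Oc1cccc(O)c1 | starting material
2 | 1,3-bis(methoxymethoxy)benzene | COCOc1cccc(OCOC)c1 | intermediate
3 | 2-[3,5-bis(methoxymethoxy)phenyl]-4,4,5,5-tetramethyl-1,3,2-dioxaborolane | COCOc1cc(OCOC)cc(c1)B1OC(C)(C)C(C)(C)O1 | intermediate (not isolated)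
4 | 3,5-bis(methoxymethoxy)phenol | COCOc1cc(O)cc(OCOC)c1 | intermediate
5 | 1-(benzyloxy)-3,5-bis(methoxymethoxy)benzene | COCOc1cc(OCOC)cc(OCc2ccccc2)c1 | intermediate
6 | N,N-dimethylcarbamoyl chloride | CN(C)C(Cl)=O | starting material
7 | [4-(benzyloxy)-2,6-bis(methoxymethoxy)phenyl]lithium | [Li]c1c(OCOC)cc(OCc2ccccc2)cc1OCOC | intermediate (not isolated)
8 | 4-(benzyloxy)-2,6-bis(methoxymethoxy)-N,N-dimethylbenzamide | CN(C)C(=O)c1c(OCOC)cc(OCc2ccccc2)cc1OCOC | intermediate (not isolated)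
9 | lithium bis[4-(benzyloxy)-2,6-bis(methoxymethoxy)phenyl](dimethylamino)methanolate | CN(C)C(O[Li])(c1c(OCOC)cc(OCc2ccccc2)cc1OCOC)c1c(OCOC)cc(OCc2ccccc2)cc1OCOC | intermediate (not isolated)
10 | bis[4-(benzyloxy)-2,6-bis(methoxymethoxy)phenyl]methanone | O=C(c1c(OCOC)cc(OCc2ccccc2)cc1OCOC)c1c(OCOC)cc(OCc2ccccc2)cc1OCOC | intermediate
11 | 4-methylphenol | Cc1ccc(O)cc1 | starting material
12 | 4-hydroxybenzaldehyde | O=Cc1ccc(O)cc1 | intermediate
13 | 4-(benzyloxy)benzaldehyde | O=Cc1ccc(OCc2ccccc2)cc1 | intermediate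
14 | dibromomethane | BrCBr | starting material
15 | lithium 1,1-bis[4-(benzyloxy)-2,6-bis(methoxymethoxy)phenyl]-2,2-dibromoethanolate | [Li]OC(C(Br)Br)(c1c(OCOC)cc(OCc2ccccc2)cc1OCOC)c1c(OCOC)cc(OCc2ccccc2)cc1OCOC | intermediate (not isolated)
16 | lithium 1,1-bis[4-(benzyloxy)-2,6-bis(methoxymethoxy)phenyl]-2-bromo-2-lithioethanolate (β-oxido carbenoid) | [Li]OC(C([Li])Br)(c1c(OCOC)cc(OCc2ccccc2)cc1OCOC)c1c(OCOC)cc(OCc2ccccc2)cc1OCOC | intermediate (not isolated)
17 | lithium 1,2-bis[4-(benzyloxy)-2,6-bis(methoxymethoxy)phenyl]ethenolate (geometry not defined) | [Li]OC(=Cc1c(OCOC)cc(OCc2ccccc2)cc1OCOC)c1c(OCOC)cc(OCc2ccccc2)cc1OCOC | intermediate (not isolated)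
18 | 1,2-bis[4-(benzyloxy)-2,6-bis(methoxymethoxy)phenyl]-3-[4-(benzyloxy)phenyl]-3-hydroxypropan-1-one (racemic diastereomer mixture) | O=C(c1c(OCOC)cc(OCc2ccccc2)cc1OCOC)C(c1c(OCOC)cc(OCc2ccccc2)cc1OCOC)C(O)c1ccc(OCc2ccccc2)cc1 | intermediate
19 | 1-[4-(benzyloxy)-2-hydroxy-6-(methoxymethoxy)phenyl]-2-[4-(benzyloxy)-2,6-bis(methoxymethoxy)phenyl]-3-[4-(benzyloxy)phenyl]-3-hydroxypropan-1-one (racemic diastereomer mixture) | O=C(c1c(O)cc(OCc2ccccc2)cc1OCOC)C(c1c(OCOC)cc(OCc2ccccc2)cc1OCOC)C(O)c1ccc(OCc2ccccc2)cc1 | intermediate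
20 | (2R,3S)-7-(benzyloxy)-2-[4-(benzyloxy)phenyl]-3-[4-(benzyloxy)-2,6-bis(methoxymethoxy)phenyl]-5-(methoxymethoxy)-2,3-dihydro-4H-chromen-4-one | COCOc1cc(OCc2ccccc2)cc(OCOC)c1[C@@H]1C(=O)c2c(OCOC)cc(OCc3ccccc3)cc2O[C@H]1c1ccc(OCc2ccccc2)cc1 | intermediate
21 | (2R,3S)-7-(benzyloxy)-2-[4-(benzyloxy)phenyl]-3-[4-(benzyloxy)-2,6-dihydroxyphenyl]-5-hydroxy-2,3-dihydro-4H-chromen-4-one | Oc1cc(OCc2ccccc2)cc(O)c1[C@@H]1C(=O)c2c(O)cc(OCc3ccccc3)cc2O[C@H]1c1ccc(OCc2ccccc2)cc1 | intermediate
22 | acetonitrile | CC#N | starting material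
23 | ketiminium chloride of 24 | CC(=[NH2+])c1c(O)c([C@@H]2C(=O)c3c(O)cc(OCc4ccccc4)cc3O[C@H]2c2ccc(OCc3ccccc3)cc2)c(O)cc1OCc1ccccc1.[Cl-] | intermediate (not isolated)
24 | (2R,3S)-3-[3-acetyl-4-(benzyloxy)-2,6-dihydroxyphenyl]-7-(benzyloxy)-2-[4-(benzyloxy)phenyl]-5-hydroxy-2,3-dihydro-4H-chromen-4-one | CC(=O)c1c(O)c([C@@H]2C(=O)c3c(O)cc(OCc4ccccc4)cc3O[C@H]2c2ccc(OCc3ccccc3)cc2)c(O)cc1OCc1ccccc1 | intermediate
25 | N,N-dimethylformamide dimethyl acetal | COC(OC)N(C)C | starting material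
26 | (E)-3-(dimethylamino)prop-2-en-1-one (enaminone) derived from 24 | CN(C)/C=C/C(=O)c1c(O)c([C@@H]2C(=O)c3c(O)cc(OCc4ccccc4)cc3O[C@H]2c2ccc(OCc3ccccc3)cc2)c(O)cc1OCc1ccccc1 | intermediate (not isolated)
27 | 5-(benzyloxy)-8-{(2R,3S)-7-(benzyloxy)-2-[4-(benzyloxy)phenyl]-5-hydroxy-4-oxo-3,4-dihydro-2H-chromen-3-yl}-7-hydroxy-4H-chromen-4-one | O=c1ccoc2c([C@@H]3C(=O)c4c(O)cc(OCc5ccccc5)cc4O[C@H]3c3ccc(OCc4ccccc4)cc3)c(O)cc(OCc3ccccc3)c12 | intermediate
28 | 4-bromophenol | Oc1ccc(Br)cc1 | starting material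
29 | 1-bromo-4-methoxybenzene | COc1ccc(Br)cc1 | intermediate
30 | (4-methoxyphenyl)magnesium bromide | COc1ccc([Mg]Br)cc1 | intermediate (not isolated)
31 | dimethyl (4-methoxyphenyl)boronate | COB(OC)c1ccc(OC)cc1 | intermediate (not isolated)
32 | (4-methoxyphenyl)boronic acid | COc1ccc(B(O)O)cc1 | intermediate
33 | (2S)-5-(benzyloxy)-8-{(2R,3S)-7-(benzyloxy)-2-[4-(benzyloxy)phenyl]-5-hydroxy-4-oxo-3,4-dihydro-2H-chromen-3-yl}-7-hydroxy-2-(4-methoxyphenyl)-2,3-dihydro-4H-chromen-4-one | COc1ccc([C@@H]2CC(=O)c3c(OCc4ccccc4)cc(O)c([C@@H]4C(=O)c5c(O)cc(OCc6ccccc6)cc5O[C@H]4c4ccc(OCc5ccccc5)cc4)c3O2)cc1 | intermediate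
34 | (2S)-8-[(2R,3S)-5,7-dihydroxy-2-(4-hydroxyphenyl)-4-oxo-3,4-dihydro-2H-chromen-3-yl]-5,7-dihydroxy-2-(4-methoxyphenyl)-2,3-dihydro-4H-chromen-4-one | COc1ccc([C@@H]2CC(=O)c3c(O)cc(O)c([C@@H]4C(=O)c5c(O)cc(O)cc5O[C@H]4c4ccc(O)cc4)c3O2)cc1 | target

**Step count and risks**

Total step count: 16. Longest linear sequence: 12 (steps 1, 2, 3, 4, 7, 8, 9, 10, 11, 12, 15, 16).

Three steps most likely to fail:

Step 7 (carbenoid 1,2-aryl shift and aldol on a hindered hexa-oxygenated benzophenone). If 10 does not take up dibromomethyllithium or the carbenoid does not rearrange cleanly, the deoxybenzoin is built without a rearrangement, setting out from 5. Lithiation as in step 4 and opening of ethylene oxide (BF3·OEt2, −78 °C) give 2-[4-(benzyloxy)-2,6-bis(methoxymethoxy)phenyl]ethan-1-ol F1. Dess–Martin oxidation gives [4-(benzyloxy)-2,6-bis(methoxymethoxy)phenyl]acetaldehyde F2. Addition of a second portion of aryllithium 7 gives 1,2-bis[4-(benzyloxy)-2,6-bis(methoxymethoxy)phenyl]ethan-1-ol F3, and a second Dess–Martin oxidation gives 1,2-bis[4-(benzyloxy)-2,6-bis(methoxymethoxy)phenyl]ethan-1-one F4. Its lithium enolate (LiN(SiMe3)2, THF, −78 °C) adds to aldehyde 13, and the route is rejoined at 18.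

Step 8 (selective acetal cleavage next to a labile benzylic alcohol). If MgBr2·OEt2 ionises the benzylic hydroxyl of 18 before it cleaves the chelated acetal, the hydroxyl is removed first, setting out from 18. MsCl/Et3N (CH2Cl2, −20 °C) gives 1,2-bis[4-(benzyloxy)-2,6-bis(methoxymethoxy)phenyl]-3-[4-(benzyloxy)phenyl]-3-(methylsulfonyloxy)propan-1-one F5. DBU eliminates it to 1,2-bis[4-(benzyloxy)-2,6-bis(methoxymethoxy)phenyl]-3-[4-(benzyloxy)phenyl]prop-2-en-1-one F6 (E/Z mixture). MgBr2·OEt2 then frees the ketone-flanking phenol to give 1-[4-(benzyloxy)-2-hydroxy-6-(methoxymethoxy)phenyl]-2-[4-(benzyloxy)-2,6-bis(methoxymethoxy)phenyl]-3-[4-(benzyloxy)phenyl]prop-2-en-1-one F7. F7 is cyclised under the step 9 conditions, where the chiral acid (the enantiomer that delivers 20) catalyses the oxa-Michael closure through the same O-protonated, ion-paired cation, and the route is rejoined at 20.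

Step 9 (the proposed new enantioselective ring closure). If enantiocontrol is inadequate, known chemistry is used, setting out from 19. An achiral acid (TsOH·H2O 5 mol %, toluene, rt) gives the racemic 2,3-trans flavanone, that is 20 together with its mirror image (2S,3R)-7-(benzyloxy)-2-[4-(benzyloxy)phenyl]-3-[4-(benzyloxy)-2,6-bis(methoxymethoxy)phenyl]-5-(methoxymethoxy)-2,3-dihydro-4H-chromen-4-one F8. The two are separated by preparative chromatography on a chiral stationary phase (supercritical CO2/MeOH), and the route is rejoined at 20.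

**Further compounds**

F1 | step 7 | 2-[4-(benzyloxy)-2,6-bis(methoxymethoxy)phenyl]ethan-1-ol | OCCc1c(OCOC)cc(OCc2ccccc2)cc1OCOC
F2 | step 7 | [4-(benzyloxy)-2,6-bis(methoxymethoxy)phenyl]acetaldehyde | O=CCc1c(OCOC)cc(OCc2ccccc2)cc1OCOC
F3 | step 7 | 1,2-bis[4-(benzyloxy)-2,6-bis(methoxymethoxy)phenyl]ethan-1-ol | OC(Cc1c(OCOC)cc(OCc2ccccc2)cc1OCOC)c1c(OCOC)cc(OCc2ccccc2)cc1OCOC
F4 | step 7 | 1,2-bis[4-(benzyloxy)-2,6-bis(methoxymethoxy)phenyl]ethan-1-one | O=C(Cc1c(OCOC)cc(OCc2ccccc2)cc1OCOC)c1c(OCOC)cc(OCc2ccccc2)cc1OCOC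
F5 | step 8 | 1,2-bis[4-(benzyloxy)-2,6-bis(methoxymethoxy)phenyl]-3-[4-(benzyloxy)phenyl]-3-(methylsulfonyloxy)propan-1-one | CS(=O)(=O)OC(c1ccc(OCc2ccccc2)cc1)C(C(=O)c1c(OCOC)cc(OCc2ccccc2)cc1OCOC)c1c(OCOC)cc(OCc2ccccc2)cc1OCOC
F6 | step 8 | 1,2-bis[4-(benzyloxy)-2,6-bis(methoxymethoxy)phenyl]-3-[4-(benzyloxy)phenyl]prop-2-en-1-one (E/Z mixture) | O=C(c1c(OCOC)cc(OCc2ccccc2)cc1OCOC)C(=Cc1ccc(OCc2ccccc2)cc1)c1c(OCOC)cc(OCc2ccccc2)cc1OCOC
F7 | step 8 | 1-[4-(benzyloxy)-2-hydroxy-6-(methoxymethoxy)phenyl]-2-[4-(benzyloxy)-2,6-bis(methoxymethoxy)phenyl]-3-[4-(benzyloxy)phenyl]prop-2-en-1-one (E/Z mixture) | O=C(c1c(O)cc(OCc2ccccc2)cc1OCOC)C(=Cc1ccc(OCc2ccccc2)cc1)c1c(OCOC)cc(OCc2ccccc2)cc1OCOC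
F8 | step 9 | (2S,3R)-7-(benzyloxy)-2-[4-(benzyloxy)phenyl]-3-[4-(benzyloxy)-2,6-bis(methoxymethoxy)phenyl]-5-(methoxymethoxy)-2,3-dihydro-4H-chromen-4-one | COCOc1cc(OCc2ccccc2)cc(OCOC)c1[C@H]1C(=O)c2c(OCOC)cc(OCc3ccccc3)cc2O[C@@H]1c1ccc(OCc2ccccc2)cc1
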